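## Retrosynthetic overview

1. Target ⇒ global desilylation and C8 O-acylation of an 8-hydroxy-elemanolide with the silyl-protected (Z)-2-(hydroxymethyl)but-2-enoic acid, made from crotonaldehyde via a (Z)-alkenyl iodide.
2. Key disconnection C6–C7: SmI2 ketyl-radical 6-exo cyclisation of an acyclic C6 aldehyde onto a C7=C11 2-(acetoxymethyl)enoate; acetate loss unveils C11=C13 and the new C6 alkoxide closes the lactone.
3. The acceptor comes from a Baylis–Hillman reaction and acetate transposition at a C7 aldehyde; the C6 aldehyde from a dimethyl acetal; the C14/C15 alcohols from lactone and acrylate reduction.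
4. C5–C10 (quaternary vinyl centre plus C5) ⇒ Claisen rearrangement of the O-allyl enol ether of 3-formylated (S)-5-(hydroxymethyl)butyrolactone (source of C8) with a Baylis–Hillman bromide from 2,2-dimethoxyacetaldehyde.
5. Ring order: cyclohexane first (radical C6–C7 bond), γ-lactone second in the same flask; the template butyrolactone is opened by reduction beforehand.

Assumption: atom labels follow elemane numbering of the target (ring C5–C10; C10 bears vinyl C1=C2 and C14H2OH; C5 bears C4(=C3H2)C15H2OH; lactone C6–O–C12(=O)–C11(=C13H2)–C7; acyloxy on C8; target = 5S,6R,7R,8S,10R). TBS = tert-butyldimethylsilyl, TES = triethylsilyl.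

## Route

Step 1
Reactants: 1 2,2-dimethoxyacetaldehyde (60% aq.); 2 methyl acrylate
Product: 3 methyl 3-hydroxy-4,4-dimethoxy-2-methylidenebutanoate (racemic)
Conditions: DABCO (1,4-diazabicyclo[2.2.2]octane, 0.5 equiv), dioxane/H2O, rt, 48 h
Reagents that add atoms: none
Why: Morita–Baylis–Hillman reaction of an activated α,α-dialkoxy aldehyde; the racemic carbinol centre is erased in step 2.

Step 2
Reactants: 3 methyl 3-hydroxy-4,4-dimethoxy-2-methylidenebutanoate
Product: 5 methyl (2Z)-2-(bromomethyl)-4,4-dimethoxybut-2-enoate, via mesylate 4 (not isolated)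
Conditions: MsCl, Et3N, CH2Cl2, 0 °C; then LiBr, acetone, rt
Reagents that add atoms: lithium bromide [Li+].[Br-]
Why: Mesylation followed by SN2' displacement with bromide is the standard allylic transposition of Baylis–Hillman adducts and gives the thermodynamic (Z)-bromide (ester trans to the acetal arm, CH2Br cis to it).

Step 3
Reactants: 6 (5S)-5-(hydroxymethyl)oxolan-2-one
Product: 7 (5S)-5-{[(triethylsilyl)oxy]methyl}oxolan-2-one
Conditions: Et3SiCl, imidazole, CH2Cl2, 0 °C
Reagents that add atoms: chlorotriethylsilane CC[Si](Cl)(CC)CC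
Why: Routine silylation; TES is chosen because a primary TES ether can later be oxidised directly to the aldehyde, and the C8 stereocentre is carried from the chiral pool.

Step 4
Reactants: 7 (5S)-5-{[(triethylsilyl)oxy]methyl}oxolan-2-one; 8 ethyl formate
Product: 9 (5S)-3-(hydroxymethylidene)-5-{[(triethylsilyl)oxy]methyl}oxolan-2-one
Conditions: NaH (2 equiv), EtOH (cat.), THF, 0 °C to rt; then AcOH (to pH 5), 0 °C
Reagents that add atoms: none
Why: Crossed Claisen condensation (α-formylation) of the lactone enolate gives the hydroxymethylidene lactone used for strigolactone-type enol ethers; C8 is not touched.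

Step 5
Reactants: 9 (5S)-3-(hydroxymethylidene)-5-{[(triethylsilyl)oxy]methyl}oxolan-2-one; 5 methyl (2Z)-2-(bromomethyl)-4,4-dimethoxybut-2-enoate
Product: 11 methyl 2-{(1S)-1-[(3S,5S)-3-formyl-2-oxo-5-{[(triethylsilyl)oxy]methyl}oxolan-3-yl]-2,2-dimethoxyethyl}prop-2-enoate, via allyl vinyl ether 10 (not isolated)
Conditions: K2CO3, DMF, 0 °C to rt; aqueous work-up; then PhMe, 120 °C (sealed tube)
Reagents that add atoms: none
Why: O-alkylation gives the (E)-enol ether, whose Claisen rearrangement through a chair transition state (lactone CH2 and acetal arm both pseudo-axial) on the lactone face anti to the C8 CH2OTES arm forms C5–C10, setting the quaternary C10 (formyl cis to that arm) and C5 in the relative configuration of the target.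

Step 6
Reactants: 11 Claisen aldehyde
Product: 12 methyl 2-{(1S)-1-[(3R,5S)-3-ethenyl-2-oxo-5-{[(triethylsilyl)oxy]methyl}oxolan-3-yl]-2,2-dimethoxyethyl}prop-2-enoate
Conditions: Ph3PCH3Br, KN(SiMe3)2, THF, −78 to 0 °C
Reagents that add atoms: methyltriphenylphosphonium bromide C[P+](c1ccccc1)(c1ccccc1)c1ccccc1.[Br-]
Why: Wittig methylenation is aldehyde-selective at low temperature over lactone and acrylate, and the non-enolisable C10 cannot epimerise.

Step 7
Reactants: 12 vinyl lactone
Product: 13 (2S,4R,5S)-4-ethenyl-4-(hydroxymethyl)-5-(3-hydroxyprop-1-en-2-yl)-6,6-dimethoxy-1-[(triethylsilyl)oxy]hexan-2-ol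
Conditions: i-Bu2AlH (6 equiv), CH2Cl2, −78 to 0 °C; aq. KNaC4H4O6
Reagents that add atoms: none
Why: Hydride reduction opens the template lactone to the C14 primary and C8 secondary alcohols and reduces the acrylate 1,2 to the C15 allylic alcohol, while acetal, silyl ether and alkenes survive.

Step 8
Reactants: 13 triol
Product: 15 tetrasilyl ether of 13 (C14-OTBS; C15-OTBS; C7-OTES; C8-OTES), via bis-TBS ether 14 (not isolated)
Conditions: t-BuMe2SiCl (2.2 equiv), imidazole, DMF, −20 to 0 °C; then Et3SiCl (1.5 equiv), rt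
Reagents that add atoms: tert-butyldimethylsilyl chloride CC(C)(C)[Si](C)(C)Cl; chlorotriethylsilane CC[Si](Cl)(CC)CC
Why: Sequential silylation exploits the faster reaction of the two primary alcohols with the bulky chloride, leaving the secondary C8 hydroxyl for the more labile TES group.

Step 9
Reactants: 15 tetrasilyl ether
Product: 16 (2S,4R,5S)-4-ethenyl-6,6-dimethoxy-2-[(triethylsilyl)oxy]-4-{[(TBS)oxy]methyl}-5-{3-[(TBS)oxy]prop-1-en-2-yl}hexanal
Conditions: (COCl)2 (4 equiv), DMSO (8 equiv), CH2Cl2, −78 to −30 °C; then Et3N, −78 °C to rt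
Reagents that add atoms: none
Why: Under Swern conditions a primary TES ether is cleaved by the chlorosulfonium salt and oxidised to the aldehyde, while secondary TES and primary TBS ethers are inert.

Step 10
Reactants: 16 C7 aldehyde; 2 methyl acrylate
Product: 17 methyl (4S,6R,7S)-6-ethenyl-3-hydroxy-8,8-dimethoxy-2-methylidene-4-[(triethylsilyl)oxy]-6-{[(TBS)oxy]methyl}-7-{3-[(TBS)oxy]prop-1-en-2-yl}octanoate (C3 epimers)
Conditions: methyl acrylate (10 equiv), DABCO (1 equiv), MeOH, rt, 72 h
Reagents that add atoms: none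
Why: Morita–Baylis–Hillman reaction of an activated α-silyloxy aldehyde installs C11–C13; the new carbinol centre is lost in step 11 so its configuration is irrelevant.

Step 11
Reactants: 17 Baylis–Hillman adduct
Product: 19 methyl (2E,4S,6R,7S)-2-(acetoxymethyl)-6-ethenyl-8,8-dimethoxy-4-[(triethylsilyl)oxy]-6-{[(TBS)oxy]methyl}-7-{3-[(TBS)oxy]prop-1-en-2-yl}oct-2-enoate, via secondary acetate 18 (not isolated)
Conditions: Ac2O, Et3N, DMAP (4-(dimethylamino)pyridine, cat.), CH2Cl2, 0 °C; then DABCO (1 equiv), THF, 60 °C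
Reagents that add atoms: acetic anhydride CC(=O)OC(C)=O
Why: Acetylation followed by DABCO-mediated SN2'/SN2 1,3-transposition gives the thermodynamic primary (E)-allylic acetate (ester trans to C8, so no butenolide can form), which is the radical acceptor.

Step 12
Reactants: 19 allylic acetate acetal
Product: 21 methyl (2E,4S,6R,7S)-2-(acetoxymethyl)-6-ethenyl-7-formyl-4-[(triethylsilyl)oxy]-6-{[(TBS)oxy]methyl}-8-[(TBS)oxy]methyl-nona-2,8-dienoate (the C6 aldehyde), via collidinium acetal salt 20 (not isolated)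
Conditions: Et3SiOTf (2 equiv), 2,4,6-collidine (3 equiv), CH2Cl2, 0 °C; then H2O
Reagents that add atoms: water O
Why: Silyl triflate/collidine acetal cleavage (pyridinium N,O-acetal, then hydrolysis) is selective for aldehyde dimethyl acetals beside silyl ethers, acetate and enoate, and its non-acidic medium protects the epimerisable β,γ-unsaturated C5 centre.

Step 13
Reactants: 21 C6 aldehyde
Product: 23 8α-(triethylsilyloxy)-14,15-bis(TBS-oxy)elema-1,3,11(13)-trien-6α,12-olide (ring stereocentres as in the target), via hydroxy ester 22 (not isolated)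
Conditions: SmI2 (2.5 equiv, 0.1 M in THF), THF, −78 to 0 °C; aq. NH4Cl
Reagents that add atoms: none
Why: Proposed new method: electron transfer from divalent samarium to the aldehyde gives a ketyl radical that adds 6-exo-trig to C7 of the enoate through an all-equatorial chair (C5 and C8 substituents equatorial, ketyl oxygen anti to the ester), setting C6 and C7 trans to each other and to their neighbours; the α-ester radical is then reduced to a samarium enolate that expels acetate (E1cB) to give C11=C13, and the C6 alkoxide lactonises onto the methyl ester; the closest known reactions are SmI2 ketyl–olefin 6-exo cyclisations onto γ-alkoxy enoates and β-eliminations of samarium enolates.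

Step 14
Reactants: 23 silylated elemanolide
Product: 24 8α-hydroxy-14,15-bis(TBS-oxy)elema-1,3,11(13)-trien-6α,12-olide
Conditions: PPTS (pyridinium p-toluenesulfonate, 0.2 equiv), MeOH/CH2Cl2, 0 °C
Reagents that add atoms: none
Why: Mild acid methanolysis cleaves the secondary TES ether much faster than the two primary TBS ethers, leaving C8–OH as the only free hydroxyl.

Step 15
Reactants: 25 (2E)-but-2-enal (crotonaldehyde)
Product: 26 (2Z)-2-iodobut-2-enal
Conditions: I2 (1.5 equiv), K2CO3, DMAP (0.2 equiv), THF/H2O (1:1), rt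
Reagents that add atoms: iodine II
Why: Amine-catalysed α-iodination of the enal (conjugate addition, iodination, elimination) gives the (Z)-α-iodoenal with CHO trans to the methyl group.

Step 16
Reactants: 26 (2Z)-2-iodobut-2-enal
Product: 27 (2Z)-2-iodobut-2-en-1-ol
Conditions: NaBH4, MeOH, 0 °C
Reagents that add atoms: none
Why: Chemoselective 1,2-reduction of the aldehyde leaves the alkenyl iodide geometry untouched.

Step 17
Reactants: 27 (2Z)-2-iodobut-2-en-1-ol
Product: 28 tert-butyl{[(2Z)-2-iodobut-2-en-1-yl]oxy}dimethylsilane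
Conditions: t-BuMe2SiCl, imidazole, CH2Cl2, rt
Reagents that add atoms: tert-butyldimethylsilyl chloride CC(C)(C)[Si](C)(C)Cl
Why: Standard silylation masks the hydroxyl that would otherwise self-acylate in step 19.

Step 18
Reactants: 28 silylated alkenyl iodide
Product: 29 (2Z)-2-{[(tert-butyldimethylsilyl)oxy]methyl}but-2-enoic acid
Conditions: Pd(OAc)2 (5 mol %), PPh3 (10 mol %), CO (1 atm), H2O, Et3N, DMF, 50 °C; dilute citric acid work-up
Reagents that add atoms: carbon monoxide [C-]#[O+]; water O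
Why: Palladium-catalysed hydroxycarbonylation (oxidative addition to zerovalent palladium, CO insertion, hydrolysis) replaces iodide by CO2H with retention, giving the angelate-type Z acid that condensation routes do not deliver.

Step 19
Reactants: 24 8α-hydroxy elemanolide; 29 (2Z)-2-{[(tert-butyldimethylsilyl)oxy]methyl}but-2-enoic acid
Product: 31 8α-[(2Z)-2-{[(TBS)oxy]methyl}but-2-enoyloxy]-14,15-bis(TBS-oxy)elema-1,3,11(13)-trien-6α,12-olide, via mixed anhydride 30 (not isolated)
Conditions: 29, 2,4,6-Cl3C6H2COCl, Et3N, PhMe, rt; then 24, PhMe, 80 °C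
Reagents that add atoms: none
Why: Yamaguchi mixed-anhydride esterification run without a nucleophilic catalyst is the established way to make angelate-type esters without Z-to-E isomerisation.

Step 20
Reactants: 31 tris-TBS ester
Product: 32 CNP0338073.1, 8α-[(2Z)-2-(hydroxymethyl)but-2-enoyloxy]-14,15-dihydroxyelema-1,3,11(13)-trien-6α,12-olide (5S,6R,7R,8S,10R)
Conditions: HF·pyridine, pyridine, THF, 0 °C to rt
Reagents that add atoms: none
Why: Buffered fluoride desilylation removes the three primary TBS ethers without touching the α-methylene lactone, the unsaturated ester or any stereocentre.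

## Compound list

1 | 2,2-dimethoxyacetaldehyde | COC(OC)C=O | starting material
2 | methyl acrylate | C=CC(=O)OC | starting material
3 | methyl 3-hydroxy-4,4-dimethoxy-2-methylidenebutanoate (racemic) | COC(OC)C(O)C(=C)C(=O)OC | intermediate
4 | methyl 3-(methanesulfonyloxy)-4,4-dimethoxy-2-methylidenebutanoate (racemic, not isolated) | COC(OC)C(OS(C)(=O)=O)C(=C)C(=O)OC | intermediate
5 | methyl (2Z)-2-(bromomethyl)-4,4-dimethoxybut-2-enoate | BrC/C(=C\C(OC)OC)C(=O)OC | intermediate
6 | (5S)-5-(hydroxymethyl)oxolan-2-one | O=C1O[C@H](CO)CC1 | starting material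
7 | (5S)-5-{[(triethylsilyl)oxy]methyl}oxolan-2-one | O=C1O[C@H](CO[Si](CC)(CC)CC)CC1 | intermediate
8 | ethyl formate | CCOC=O | starting material
9 | (5S)-3-(hydroxymethylidene)-5-{[(triethylsilyl)oxy]methyl}oxolan-2-one (enol form of the 3-formyl lactone, E/Z enol mixture) | O=C1O[C@H](CO[Si](CC)(CC)CC)CC1=CO | intermediate
10 | methyl (2E)-4,4-dimethoxy-2-({[(E)-{(5S)-2-oxo-5-[(triethylsilyloxy)methyl]oxolan-3-ylidene}methyl]oxy}methyl)but-2-enoate (not isolated) | O=C1O[C@H](CO[Si](CC)(CC)CC)C/C1=C\OC/C(=C\C(OC)OC)C(=O)OC | intermediate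
11 | methyl 2-{(1S)-1-[(3S,5S)-3-formyl-2-oxo-5-{[(triethylsilyl)oxy]methyl}oxolan-3-yl]-2,2-dimethoxyethyl}prop-2-enoate | O=C1O[C@H](CO[Si](CC)(CC)CC)C[C@@]1(C=O)[C@@H](C(OC)OC)C(=C)C(=O)OC | intermediate
12 | methyl 2-{(1S)-1-[(3R,5S)-3-ethenyl-2-oxo-5-{[(triethylsilyl)oxy]methyl}oxolan-3-yl]-2,2-dimethoxyethyl}prop-2-enoate | O=C1O[C@H](CO[Si](CC)(CC)CC)C[C@@]1(C=C)[C@@H](C(OC)OC)C(=C)C(=O)OC | intermediate
13 | (2S,4R,5S)-4-ethenyl-4-(hydroxymethyl)-5-(3-hydroxyprop-1-en-2-yl)-6,6-dimethoxy-1-[(triethylsilyl)oxy]hexan-2-ol | C=C[C@](CO)(C[C@H](O)CO[Si](CC)(CC)CC)[C@@H](C(OC)OC)C(=C)CO | intermediate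
14 | 13 with the C14 and C15 hydroxyls as TBS ethers, C8–OH free (not isolated) | C=C[C@](CO[Si](C)(C)C(C)(C)C)(C[C@H](O)CO[Si](CC)(CC)CC)[C@@H](C(OC)OC)C(=C)CO[Si](C)(C)C(C)(C)C | intermediate
15 | tetrasilyl ether of 13: C14-OTBS, C15-OTBS, C7-OTES, C8-OTES, C6 dimethyl acetal | C=C[C@](CO[Si](C)(C)C(C)(C)C)(C[C@H](O[Si](CC)(CC)CC)CO[Si](CC)(CC)CC)[C@@H](C(OC)OC)C(=C)CO[Si](C)(C)C(C)(C)C | intermediate
16 | C7 aldehyde: 15 with the primary TES ether oxidised to CHO | C=C[C@](CO[Si](C)(C)C(C)(C)C)(C[C@H](O[Si](CC)(CC)CC)C=O)[C@@H](C(OC)OC)C(=C)CO[Si](C)(C)C(C)(C)C | intermediate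
17 | Baylis–Hillman adduct of 16 with methyl acrylate (C7 carbinol epimers) | C=C[C@](CO[Si](C)(C)C(C)(C)C)(C[C@H](O[Si](CC)(CC)CC)C(O)C(=C)C(=O)OC)[C@@H](C(OC)OC)C(=C)CO[Si](C)(C)C(C)(C)C | intermediate
18 | secondary C7 acetate of 17 (not isolated) | C=C[C@](CO[Si](C)(C)C(C)(C)C)(C[C@H](O[Si](CC)(CC)CC)C(OC(C)=O)C(=C)C(=O)OC)[C@@H](C(OC)OC)C(=C)CO[Si](C)(C)C(C)(C)C | intermediate
19 | transposed primary (E)-allylic acetate: C7=C11(CO2Me)CH2OAc, ester trans to C8 | C=C[C@](CO[Si](C)(C)C(C)(C)C)(C[C@H](O[Si](CC)(CC)CC)/C=C(/C(=O)OC)COC(C)=O)[C@@H](C(OC)OC)C(=C)CO[Si](C)(C)C(C)(C)C | intermediate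
20 | C6 methoxy(2,4,6-collidinium) N,O-acetal triflate from 19 (C6 epimers, not isolated) | C=C[C@](CO[Si](C)(C)C(C)(C)C)(C[C@H](O[Si](CC)(CC)CC)/C=C(/C(=O)OC)COC(C)=O)[C@@H](C(OC)[n+]1c(C)cc(C)cc1C)C(=C)CO[Si](C)(C)C(C)(C)C.[O-]S(=O)(=O)C(F)(F)F | intermediate
21 | C6 aldehyde: 19 with the dimethyl acetal replaced by CHO (cyclisation substrate) | C=C[C@](CO[Si](C)(C)C(C)(C)C)(C[C@H](O[Si](CC)(CC)CC)/C=C(/C(=O)OC)COC(C)=O)[C@@H](C=O)C(=C)CO[Si](C)(C)C(C)(C)C | intermediate
22 | cyclohexanol hydroxy ester: 6α-OH, 7β-[1-(methoxycarbonyl)ethenyl], 8α-OTES, ring stereocentres as in target (not isolated) | C=C[C@]1(CO[Si](C)(C)C(C)(C)C)C[C@H](O[Si](CC)(CC)CC)[C@@H](C(=C)C(=O)OC)[C@H](O)[C@H]1C(=C)CO[Si](C)(C)C(C)(C)C | intermediate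
23 | 8α-(triethylsilyloxy)-14,15-bis(TBS-oxy)elema-1,3,11(13)-trien-6α,12-olide | C=C[C@]1(CO[Si](C)(C)C(C)(C)C)C[C@H](O[Si](CC)(CC)CC)[C@H]2C(=C)C(=O)O[C@@H]2[C@H]1C(=C)CO[Si](C)(C)C(C)(C)C | intermediate
24 | 8α-hydroxy-14,15-bis(TBS-oxy)elema-1,3,11(13)-trien-6α,12-olide | C=C[C@]1(CO[Si](C)(C)C(C)(C)C)C[C@H](O)[C@H]2C(=C)C(=O)O[C@@H]2[C@H]1C(=C)CO[Si](C)(C)C(C)(C)C | intermediate
25 | (2E)-but-2-enal (crotonaldehyde) | C/C=C/C=O | starting material
26 | (2Z)-2-iodobut-2-enal | C/C=C(\I)C=O | intermediate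
27 | (2Z)-2-iodobut-2-en-1-ol | C/C=C(\I)CO | intermediate
28 | tert-butyl{[(2Z)-2-iodobut-2-en-1-yl]oxy}dimethylsilane | C/C=C(\I)CO[Si](C)(C)C(C)(C)C | intermediate
29 | (2Z)-2-{[(tert-butyldimethylsilyl)oxy]methyl}but-2-enoic acid | C/C=C(\C(O)=O)CO[Si](C)(C)C(C)(C)C | intermediate
30 | mixed anhydride of 29 with 2,4,6-trichlorobenzoic acid (not isolated) | C/C=C(\C(=O)OC(=O)c1c(Cl)cc(Cl)cc1Cl)CO[Si](C)(C)C(C)(C)C | intermediate
31 | 8α-[(2Z)-2-{[(TBS)oxy]methyl}but-2-enoyloxy]-14,15-bis(TBS-oxy)elema-1,3,11(13)-trien-6α,12-olide | C=C[C@]1(CO[Si](C)(C)C(C)(C)C)C[C@H](OC(=O)/C(=C\C)CO[Si](C)(C)C(C)(C)C)[C@H]2C(=C)C(=O)O[C@@H]2[C@H]1C(=C)CO[Si](C)(C)C(C)(C)C | intermediate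
32 | CNP0338073.1 | C=C[C@]1(CO)C[C@H](OC(=O)/C(=C\C)CO)[C@H]2C(=C)C(=O)O[C@@H]2[C@H]1C(=C)CO | target

## Step count and fallbacks

Total step count: 20. Longest linear sequence: 14 steps (steps 3–14, 19, 20 from 6; equally steps 1, 2, 5–14, 19, 20 from 1).

Three steps most likely to fail:

Step 5 (O-allylation/Claisen). C-alkylation could compete with O-alkylation, and chair/boat or facial leakage in the crowded rearrangement would erode C5/C10. The fallback sets out from 9 (with 3) and comes back at 11. Compound 3 is converted with Boc2O/DMAP into the tert-butyl carbonate methyl 3-[(tert-butoxycarbonyl)oxy]-4,4-dimethoxy-2-methylidenebutanoate F1. Then 9 is C-allylated directly with F1 under Lewis-base catalysis by hydroquinidine 1,4-phthalazinediyl diether (10 mol %, PhMe, rt), or its quinine-derived pseudo-enantiomer if that proves the matched partner. The amine adds SN2' to F1 with loss of CO2 and tert-butoxide, the liberated base deprotonates 9, and the C10 carbon nucleophile adds SN2' at C5 of the allyl-ammonium ion. The C5–C10 bond is thus made without an enol ether or pericyclic step, with C5 under catalyst control and C10 under lactone control.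

Step 13 (samarium ketyl cyclisation/elimination/lactonisation). Direct reduction of the acetoxymethyl enoate, loss of the γ-silyloxy group or incomplete acetate elimination could divert the cascade. The fallback sets out from 16 and comes back at 23, keeping the radical C6–C7 closure but separating it from methylene formation. Wittig olefination of 16 with methyl (triphenylphosphoranylidene)acetate gives the plain (E)-enoate acetal F2. Acetal cleavage as in step 12, through the collidinium acetal salt F3 (not isolated), gives the enoate aldehyde F4. SmI2/MeOH in THF at −78 °C then effects an ordinary ketyl–olefin 6-exo cyclisation to the hydroxy ester F5, which lactonises in the flask to the saturated trans-lactone F6. α-Methylenation follows: LiN(i-Pr)2, then Me2N=CH2+ I− to the Mannich base F7; MeI to the methiodide F8 (not isolated); NaHCO3 elimination returns 23.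

Step 19 (esterification of the hindered C8 alcohol with a Z, α-branched acid). Slow acylation or Z-to-E isomerisation of the activated acid is the danger. The fallback sets out from 24 and 28 and comes back at 31. Palladium-catalysed alkoxycarbonylation (Pd(OAc)2/Xantphos, CO 1 atm, Et3N, PhMe, 70 °C) couples the alkenyl iodide 28 with alcohol 24 with retention of the Z geometry. The acyl carbon is built on the alcohol from CO instead of activating acid 29; this fallback makes no new compound, hence the entry F0.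

Further compounds

F1 | step 5 | methyl 3-[(tert-butoxycarbonyl)oxy]-4,4-dimethoxy-2-methylidenebutanoate (racemic) | COC(OC)C(OC(=O)OC(C)(C)C)C(=C)C(=O)OC
F2 | step 13 | (E)-enoate acetal: 16 with CHO converted to (E)-CH=CH–CO2Me | C=C[C@](CO[Si](C)(C)C(C)(C)C)(C[C@H](O[Si](CC)(CC)CC)/C=C/C(=O)OC)[C@@H](C(OC)OC)C(=C)CO[Si](C)(C)C(C)(C)C
F3 | step 13 | collidinium acetal salt of F2 (C6 epimers, not isolated) | C=C[C@](CO[Si](C)(C)C(C)(C)C)(C[C@H](O[Si](CC)(CC)CC)/C=C/C(=O)OC)[C@@H](C(OC)[n+]1c(C)cc(C)cc1C)C(=C)CO[Si](C)(C)C(C)(C)C.[O-]S(=O)(=O)C(F)(F)F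
F4 | step 13 | enoate aldehyde: F2 with the acetal replaced by CHO | C=C[C@](CO[Si](C)(C)C(C)(C)C)(C[C@H](O[Si](CC)(CC)CC)/C=C/C(=O)OC)[C@@H](C=O)C(=C)CO[Si](C)(C)C(C)(C)C
F5 | step 13 | cyclohexanol hydroxy ester with a 7β-CH2CO2Me arm (not isolated) | C=C[C@]1(CO[Si](C)(C)C(C)(C)C)C[C@H](O[Si](CC)(CC)CC)[C@@H](CC(=O)OC)[C@H](O)[C@H]1C(=C)CO[Si](C)(C)C(C)(C)C
F6 | step 13 | 11,13-dihydro-13-nor lactone: 8α-(triethylsilyloxy)-14,15-bis(TBS-oxy)elema-1,3-dien-6α,12-olide lacking C13 | C=C[C@]1(CO[Si](C)(C)C(C)(C)C)C[C@H](O[Si](CC)(CC)CC)[C@H]2CC(=O)O[C@@H]2[C@H]1C(=C)CO[Si](C)(C)C(C)(C)C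
F7 | step 13 | Mannich base: 11-[(dimethylamino)methyl] derivative of F6 (C11 epimers) | C=C[C@]1(CO[Si](C)(C)C(C)(C)C)C[C@H](O[Si](CC)(CC)CC)[C@H]2C(CN(C)C)C(=O)O[C@@H]2[C@H]1C(=C)CO[Si](C)(C)C(C)(C)C
F8 | step 13 | methiodide of F7 (not isolated) | C=C[C@]1(CO[Si](C)(C)C(C)(C)C)C[C@H](O[Si](CC)(CC)CC)[C@H]2C(C[N+](C)(C)C)C(=O)O[C@@H]2[C@H]1C(=C)CO[Si](C)(C)C(C)(C)C.[I-]
F0 | step 19 | none | none
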